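The route cuts ring C at O1–C8a and C4–C4a. Both bonds end on neighbouring carbons of ring A, and the C5 oxygen flanks C4a. A 3,5-dialkoxybenzyne is polarised in just this way, taking the nucleophile at the remote carbon and the anion beside the ether. One fluoride-triggered (4+2) annulation joins ring A to an open-chain O–C2–C3–C4 unit that already bears ring B. It forms one C–O bond, one C–C bond and ring C. The partners are an ortho-silylaryl triflate made from phloroglucinol and the Z enol of an alpha-formyl arylacetate with bromine on ring B. The acid-labile side chain enters last by a Heck reaction.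

Key step: step 9

Remark on the chemistry: ring B of the target has OMe at C4' between OH and the side chain whereas 5-bromovanillin has OH there, so the methyl group is moved in steps 5 and 6; the ester alkyl group is lost in the key step and is taken as ethyl because ethyl diazoacetate is the commercial diazo ester.

Step 1
Reactants: 1 phloroglucinol (benzene-1,3,5-triol)
Product: 2 3,5-bis(methoxymethoxy)phenol
Conditions: MOMCl (2.0 equiv), i-Pr2NEt (2.5 equiv), DMF, 0 °C to rt; chromatography
Reagents that add atoms: chloromethyl methyl ether, COCCl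
Why: Williamson-type O-alkylation of a threefold symmetric triol is statistical but dependable, and the bis-ether should separate on silica from the mono-ether (resubmitted) and the tris-ether.

Step 2
Reactants: 2 3,5-bis(methoxymethoxy)phenol
Product: 3 2-bromo-3,5-bis(methoxymethoxy)phenol
Conditions: NBS (1.0 equiv), i-Pr2NH (10 mol %), CH2Cl2, −78 to 0 °C
Reagents that add atoms: N-bromosuccinimide, O=C1CCC(=O)N1Br
Why: In this electrophilic aromatic bromination the two equivalent positions ortho to the free OH are less crowded than C4 between two MOM ethers, the N-bromoamine is delivered by hydrogen bonding to the phenol, and one equivalent of NBS in the cold limits double bromination.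

Step 3
Reactants: 3 2-bromo-3,5-bis(methoxymethoxy)phenol
Product: 4 [2-bromo-3,5-bis(methoxymethoxy)phenoxy]trimethylsilane
Conditions: HMDS (1.0 equiv), THF, reflux; evaporation, used crude
Reagents that add atoms: hexamethyldisilazane, C[Si](C)(C)N[Si](C)(C)C
Why: O-silylation of a phenol with HMDS gives only ammonia beside the product, so the moisture-sensitive silyl ether needs no aqueous work-up or chromatography.

Step 4
Reactants: 4 [2-bromo-3,5-bis(methoxymethoxy)phenoxy]trimethylsilane
Product: 7 3,5-bis(methoxymethoxy)-2-(trimethylsilyl)phenyl trifluoromethanesulfonate, via aryllithium 5 (not isolated), via lithium phenoxide 6 (not isolated)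
Conditions: n-BuLi (1.1 equiv), THF, −78 °C; then Tf2O (1.2 equiv), −78 to 0 °C; cold aq. NaHCO3; Et3N-deactivated silica
Reagents that add atoms: trifluoromethanesulfonic anhydride, O=S(=O)(OS(=O)(=O)C(F)(F)F)C(F)(F)F
Why: Bromine–lithium exchange outruns ortho-lithiation at −78 °C, aryllithium 5 undergoes the O-to-C silyl shift (retro-Brook rearrangement) to phenoxide 6, and triflation in the same flask avoids isolating the free ortho-silylphenol, which is prone to protodesilylation.

Step 5
Reactants: 8 5-bromovanillin (3-bromo-4-hydroxy-5-methoxybenzaldehyde)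
Product: 9 3-bromo-4,5-dihydroxybenzaldehyde
Conditions: AlCl3 (1.2 equiv), pyridine (4.5 equiv), CH2Cl2, reflux; then aq. HCl
Reagents that add atoms: none
Why: In this Lewis acid demethylation of an ortho-hydroxyaryl methyl ether, aluminium binds the phenoxide and the neighbouring methoxy oxygen and pyridine removes the methyl group by SN2 attack, while aldehyde and bromide are untouched.

Step 6
Reactants: 9 3-bromo-4,5-dihydroxybenzaldehyde
Product: 10 3-bromo-5-hydroxy-4-methoxybenzaldehyde
Conditions: MeI (1.2 equiv), Li2CO3 (1.5 equiv), DMF, 40 °C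
Reagents that add atoms: iodomethane, CI
Why: This Williamson methylation is chemoselective because the 4-OH, para to the formyl group and ortho to bromine, is clearly the more acidic phenol, so the weak base ionises only that oxygen.

Step 7
Reactants: 10 3-bromo-5-hydroxy-4-methoxybenzaldehyde
Product: 11 3-bromo-4-methoxy-5-(methoxymethoxy)benzaldehyde
Conditions: MOMCl (1.3 equiv), i-Pr2NEt (1.6 equiv), CH2Cl2, 0 °C to rt
Reagents that add atoms: chloromethyl methyl ether, COCCl
Why: Standard O-alkylation of the remaining phenol gives an acetal that resists fluoride, enolate and alkoxide and falls together with the ring A groups in step 10.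

Step 8
Reactants: 11 3-bromo-4-methoxy-5-(methoxymethoxy)benzaldehyde; 12 ethyl diazoacetate
Product: 14 ethyl (Z)-2-[3-bromo-4-methoxy-5-(methoxymethoxy)phenyl]-3-hydroxyprop-2-enoate, via formyl ester tautomer 13 (not isolated)
Conditions: HBF4·OEt2 (10 mol %), CH2Cl2, −78 °C, slow addition of 12 (1.3 equiv); Et3N quench at −78 °C
Reagents that add atoms: none
Why: The diazo carbon adds to the protonated aldehyde and a 1,2-aryl shift with loss of N2 follows (the known acid-catalysed formal insertion of diazo esters into the aryl–CHO bond of aromatic aldehydes), which should give 13 and then its hydrogen-bonded Z enol 14, with the para methoxy group favouring aryl over hydride migration and the low temperature sparing the MOM ether.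

Step 9
Reactants: 7 3,5-bis(methoxymethoxy)-2-(trimethylsilyl)phenyl trifluoromethanesulfonate; 14 ethyl (Z)-2-[3-bromo-4-methoxy-5-(methoxymethoxy)phenyl]-3-hydroxyprop-2-enoate
Product: 18 3-[3-bromo-4-methoxy-5-(methoxymethoxy)phenyl]-5,7-bis(methoxymethoxy)-4H-chromen-4-one, via aryne 15 (not isolated), via caesium enolate 16 (not isolated), via aryl anion adduct 17 (not isolated)
Conditions: 7 (1.5 equiv), 14 (1.0 equiv), CsF (4 equiv), dry THF, 65 °C, sealed vessel
Reagents that add atoms: none
Why: Proposed new method: fluoride takes silicon from 7 and triflate departs to give aryne 15, CsF also turns the vinylogous acid 14 into enolate 16, the terminal oxygen of 16 adds to the aryne carbon remote from the neighbouring MOM ether (O1–C8a), and aryl anion 17, placed beside that ether, adds to the cis ester carbonyl and expels ethoxide (C4a–C4). The closest known reaction type is the fluoride-induced annulation of arynes with salicylate esters to xanthones, in which a phenoxide does what the open-chain enolate must do here. Ring C closes by a 6-exo-trig addition–elimination at the ester carbon, and no stereocentre is formed. Site selectivity on the aryne comes from the inductive distortion by the oxygen that becomes O5, which makes the far terminus the more linear and electrophilic one and stabilises the charge next to the ether. O-arylation has to beat C-arylation with acyl transfer, the usual path of beta-dicarbonyl compounds, and this rests on the unhindered terminal oxygen set against a fully substituted alpha carbon screened by the twisted ring B. Closure also needs the U-shaped Z enolate, so THF without crown ether or polar cosolvent is chosen to keep caesium bridging both oxygens, and the excess of 7 consumes the ethanol released.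

Step 10
Reactants: 18 3-[3-bromo-4-methoxy-5-(methoxymethoxy)phenyl]-5,7-bis(methoxymethoxy)-4H-chromen-4-one
Product: 19 3-(3-bromo-5-hydroxy-4-methoxyphenyl)-5,7-dihydroxy-4H-chromen-4-one
Conditions: conc. HCl (cat.), MeOH, 50 °C
Reagents that add atoms: none
Why: Acid-catalysed acetal exchange with methanol removes all three MOM groups without touching the chromenone, bromide or methyl ether, and it is placed before the Heck reaction because the tertiary allylic alcohol of the target would ionise in acid.

Step 11
Reactants: 19 3-(3-bromo-5-hydroxy-4-methoxyphenyl)-5,7-dihydroxy-4H-chromen-4-one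
Product: 20 3-[3-(acetyloxy)-5-bromo-4-methoxyphenyl]-4-oxo-4H-chromene-5,7-diyl diacetate
Conditions: Ac2O (6 equiv), pyridine, DMAP (cat.), rt
Reagents that add atoms: acetic anhydride, CC(=O)OC(C)=O
Why: DMAP-catalysed acetylation caps all three phenols including the chelated 5-OH, which removes the acidic protons and the 5-OH/4-oxo binding site that could tie up palladium in the next step.

Step 12
Reactants: 20 3-[3-(acetyloxy)-5-bromo-4-methoxyphenyl]-4-oxo-4H-chromene-5,7-diyl diacetate; 21 2-methylbut-3-en-2-ol
Product: 22 3-{3-(acetyloxy)-5-[(E)-3-hydroxy-3-methylbut-1-enyl]-4-methoxyphenyl}-4-oxo-4H-chromene-5,7-diyl diacetate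
Conditions: 21 (4 equiv), Pd(OAc)2 (5 mol %), P(o-tol)3 (15 mol %), Et3N (3 equiv), DMF, 100 °C, sealed tube
Reagents that add atoms: none
Why: In this Heck reaction the aryl bromide adds oxidatively to zerovalent palladium, the aryl group is transferred syn to the terminal alkene carbon, and syn beta-hydride elimination, possible only from the benzylic CH2 because the carbinol carbon is quaternary, sets the E alkene.

Step 13
Reactants: 22 3-{3-(acetyloxy)-5-[(E)-3-hydroxy-3-methylbut-1-enyl]-4-methoxyphenyl}-4-oxo-4H-chromene-5,7-diyl diacetate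
Product: 23 3-{3-hydroxy-5-[(E)-3-hydroxy-3-methylbut-1-enyl]-4-methoxyphenyl}-5,7-dihydroxy-4H-chromen-4-one (target)
Conditions: K2CO3 (3.5 equiv), MeOH, 0 °C; pH 7 phosphate buffer
Reagents that add atoms: none
Why: Base-mediated transesterification cleaves aryl acetates quickly in the cold, the pyranone and the E alkene are unaffected, and the neutral quench keeps the tertiary allylic alcohol away from acid.

Compound list
1 | phloroglucinol | Oc1cc(O)cc(O)c1 | starting material
2 | 3,5-bis(methoxymethoxy)phenol | COCOc1cc(O)cc(OCOC)c1 | intermediate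
3 | 2-bromo-3,5-bis(methoxymethoxy)phenol | COCOc1cc(O)c(Br)c(OCOC)c1 | intermediate
4 | [2-bromo-3,5-bis(methoxymethoxy)phenoxy]trimethylsilane | COCOc1cc(O[Si](C)(C)C)c(Br)c(OCOC)c1 | intermediate
5 | [2,4-bis(methoxymethoxy)-6-(trimethylsilyloxy)phenyl]lithium (not isolated) | COCOc1cc(O[Si](C)(C)C)c([Li])c(OCOC)c1 | intermediate
6 | lithium 3,5-bis(methoxymethoxy)-2-(trimethylsilyl)phenoxide (not isolated) | COCOc1cc([O-])c([Si](C)(C)C)c(OCOC)c1.[Li+] | intermediate
7 | 3,5-bis(methoxymethoxy)-2-(trimethylsilyl)phenyl trifluoromethanesulfonate | COCOc1cc(OCOC)c([Si](C)(C)C)c(OS(=O)(=O)C(F)(F)F)c1 | intermediate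
8 | 5-bromovanillin | COc1cc(C=O)cc(Br)c1O | starting material
9 | 3-bromo-4,5-dihydroxybenzaldehyde | O=Cc1cc(O)c(O)c(Br)c1 | intermediate
10 | 3-bromo-5-hydroxy-4-methoxybenzaldehyde | COc1c(O)cc(C=O)cc1Br | intermediate
11 | 3-bromo-4-methoxy-5-(methoxymethoxy)benzaldehyde | COCOc1cc(C=O)cc(Br)c1OC | intermediate
12 | ethyl diazoacetate | CCOC(=O)C=[N+]=[N-] | starting material
13 | ethyl 2-[3-bromo-4-methoxy-5-(methoxymethoxy)phenyl]-3-oxopropanoate (racemic, configurationally labile, not isolated) | CCOC(=O)C(C=O)c1cc(Br)c(OC)c(OCOC)c1 | intermediate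
14 | ethyl (Z)-2-[3-bromo-4-methoxy-5-(methoxymethoxy)phenyl]-3-hydroxyprop-2-enoate | CCOC(=O)/C(=C\O)c1cc(Br)c(OC)c(OCOC)c1 | intermediate
15 | 3,5-bis(methoxymethoxy)benzyne (not isolated) | C1#CC(OCOC)=CC(OCOC)=C1 | intermediate
16 | caesium (Z)-enolate of 14 (not isolated) | CCOC(=O)/C(=C\[O-])c1cc(Br)c(OC)c(OCOC)c1.[Cs+] | intermediate
17 | caesium 2-{(Z)-2-aryl-2-(ethoxycarbonyl)ethenyloxy}-4,6-bis(methoxymethoxy)phenyl anion, aryl = ring B of 14 (not isolated) | CCOC(=O)/C(=C\Oc1cc(OCOC)cc(OCOC)[c-]1)c1cc(Br)c(OC)c(OCOC)c1.[Cs+] | intermediate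
18 | 3-[3-bromo-4-methoxy-5-(methoxymethoxy)phenyl]-5,7-bis(methoxymethoxy)-4H-chromen-4-one | COCOc1cc(OCOC)c2c(c1)occ(-c1cc(Br)c(OC)c(OCOC)c1)c2=O | intermediate
19 | 3-(3-bromo-5-hydroxy-4-methoxyphenyl)-5,7-dihydroxy-4H-chromen-4-one | COc1c(O)cc(-c2coc3cc(O)cc(O)c3c2=O)cc1Br | intermediate
20 | 3-[3-(acetyloxy)-5-bromo-4-methoxyphenyl]-4-oxo-4H-chromene-5,7-diyl diacetate | COc1c(OC(C)=O)cc(-c2coc3cc(OC(C)=O)cc(OC(C)=O)c3c2=O)cc1Br | intermediate
21 | 2-methylbut-3-en-2-ol | C=CC(C)(C)O | starting material
22 | 3-{3-(acetyloxy)-5-[(E)-3-hydroxy-3-methylbut-1-enyl]-4-methoxyphenyl}-4-oxo-4H-chromene-5,7-diyl diacetate | COc1c(OC(C)=O)cc(-c2coc3cc(OC(C)=O)cc(OC(C)=O)c3c2=O)cc1/C=C/C(C)(C)O | intermediate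
23 | 3-{3-hydroxy-5-[(E)-3-hydroxy-3-methylbut-1-enyl]-4-methoxyphenyl}-5,7-dihydroxy-4H-chromen-4-one | COc1c(O)cc(-c2coc3cc(O)cc(O)c3c2=O)cc1/C=C/C(C)(C)O | target

Total step count: 13
Longest linear sequence: 9 steps (steps 5–13 from 8; equally steps 1–4 and 9–13 from 1)

Steps most likely to fail

1. Step 9.
- **What may go wrong:** Arylation may occur at the alpha carbon and be followed by formyl transfer. O-arylation may proceed from the extended E enolate, after which the aryl anion cannot reach the ester and is only protonated. The released ethoxide may consume aryne or open the pyranone.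
- **Fallback:** This is known deoxybenzoin chemistry without an aryne, and it sets out from 14 and 1 and comes back at 19. Hot NaOH in aqueous ethanol removes the formyl group of 14 by retro-Claisen cleavage and saponifies the ester to 2-[3-bromo-4-methoxy-5-(methoxymethoxy)phenyl]acetic acid F1. Friedel–Crafts acylation of phloroglucinol 1 with F1 in BF3·OEt2 at about 85 °C, during which the MOM ether is lost, should give 2-(3-bromo-5-hydroxy-4-methoxyphenyl)-1-(2,4,6-trihydroxyphenyl)ethan-1-one F2. A Vilsmeier-type one-carbon insertion (DMF, MeSO2Cl, BF3·OEt2, 60 °C) formylates the methylene group and closes ring C to give triol 19, from which step 11 continues.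

2. Step 8.
- **What may go wrong:** Hydride may migrate instead of aryl, leading to the beta-keto ester series. The acid may strip the MOM ether.
- **Fallback:** The arylacetate is built first and then formylated, setting out from 11 and coming back at 14.
  - Pinnick oxidation (NaClO2, NaH2PO4, 2-methylbut-2-ene, t-BuOH–water) gives 3-bromo-4-methoxy-5-(methoxymethoxy)benzoic acid F3.
  - ClCO2Et and Et3N in THF at 0 °C give the mixed ethyl carbonic anhydride F4.
  - Ethereal CH2N2 converts F4 into 1-[3-bromo-4-methoxy-5-(methoxymethoxy)phenyl]-2-diazoethan-1-one F5.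
  - Wolff rearrangement (silver benzoate, Et3N, EtOH) completes the Arndt–Eistert homologation to ethyl 2-[3-bromo-4-methoxy-5-(methoxymethoxy)phenyl]acetate F6.
  - Crossed Claisen condensation of F6 with ethyl formate and NaH in THF, followed by a cold citric acid quench, gives 14.

3. Step 2.
- **What may go wrong:** Bromination may occur para to the hydroxyl group between the two MOM ethers. Twofold bromination of the very electron-rich ring is also possible.
- **Fallback:** Silicon is placed by directed ortho-metalation instead of through a halide, setting out from 2 and coming back at 6. ClCONEt2 and NaH in THF give 3,5-bis(methoxymethoxy)phenyl N,N-diethylcarbamate F7. s-BuLi and TMEDA in THF at −78 °C lithiate the position between the carbamate and a MOM ether, the strongest directing pair, and TMSCl gives 3,5-bis(methoxymethoxy)-2-(trimethylsilyl)phenyl N,N-diethylcarbamate F8. LiAlH4 in THF cleaves the carbamate to 3,5-bis(methoxymethoxy)-2-(trimethylsilyl)phenol F9. This phenol is not chromatographed but deprotonated with n-BuLi at −78 °C to phenoxide 6, where step 4 resumes with Tf2O.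

Further compounds
F1 | step 9 | 2-[3-bromo-4-methoxy-5-(methoxymethoxy)phenyl]acetic acid | COCOc1cc(CC(=O)O)cc(Br)c1OC
F2 | step 9 | 2-(3-bromo-5-hydroxy-4-methoxyphenyl)-1-(2,4,6-trihydroxyphenyl)ethan-1-one | COc1c(O)cc(CC(=O)c2c(O)cc(O)cc2O)cc1Br
F3 | step 8 | 3-bromo-4-methoxy-5-(methoxymethoxy)benzoic acid | COCOc1cc(C(=O)O)cc(Br)c1OC
F4 | step 8 | 3-bromo-4-methoxy-5-(methoxymethoxy)benzoic ethyl carbonic anhydride | CCOC(=O)OC(=O)c1cc(Br)c(OC)c(OCOC)c1
F5 | step 8 | 1-[3-bromo-4-methoxy-5-(methoxymethoxy)phenyl]-2-diazoethan-1-one | COCOc1cc(C(=O)C=[N+]=[N-])cc(Br)c1OC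
F6 | step 8 | ethyl 2-[3-bromo-4-methoxy-5-(methoxymethoxy)phenyl]acetate | CCOC(=O)Cc1cc(Br)c(OC)c(OCOC)c1
F7 | step 2 | 3,5-bis(methoxymethoxy)phenyl N,N-diethylcarbamate | CCN(CC)C(=O)Oc1cc(OCOC)cc(OCOC)c1
F8 | step 2 | 3,5-bis(methoxymethoxy)-2-(trimethylsilyl)phenyl N,N-diethylcarbamate | CCN(CC)C(=O)Oc1cc(OCOC)cc(OCOC)c1[Si](C)(C)C
F9 | step 2 | 3,5-bis(methoxymethoxy)-2-(trimethylsilyl)phenol | COCOc1cc(O)c([Si](C)(C)C)c(OCOC)c1
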